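## Analysis of the target

The target (17) is a 2,3-dihydro-1H-indene: the resorcinol ring A (C3a, C4 to C7, C7a; hydroxyls on C4 and C6) is fused to the five-membered ring B (C1, C2, C3, C3a, C7a). Ring B carries three contiguous stereocentres: C1 bears a 4-hydroxybenzoyl group (its aryl ring is called ring E here), C2 the 4-hydroxyphenyl ring C and C3 the 3,5-dihydroxyphenyl ring D. All three substituents stand on the same face of ring B, and the configuration is (1R,2R,3R). C1 is benzylic and α to an aryl ketone, so it epimerizes easily, and with the aroyl group cis to ring C this is unlikely to be the more stable arrangement at that centre; C3 is doubly benzylic. The six free phenols make the compound electron-rich and sensitive to oxidants, strong acids and bases, which limits what can be done once they are unmasked. The hard part is therefore not the carbon skeleton but the all-cis triad with a labile C1, which has to be set late and under kinetic control. The plan rests on one feature: C1 carries an acyl carbon and C3 carries ring D. A ring A unit with a keto ester on C7a and an alkyne on C3a, whose outer carbon (the future C2) already holds ring C, can therefore take up ring D at C3 and join C2 to the keto carbon C1 in one operation that closes ring B and leaves C1 as a carbinol that cannot enolize.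

## Retrosynthetic reasoning

**C1–H (17 to 15).** The last bond made is C1–H. C1 is the only centre of 17 that can epimerize, so it is traced back to carbinol 15, in which C1 is quaternary and carries a hydroxyl in place of the hydrogen. Cutting here, and not at C2 or C3, means that no later step can touch the labile centre. The forward reaction has to cleave the C1–O bond of the α-hydroxy ketone reductively and protonate the resulting enolate 16 on the face opposite the C2 aryl group.

**C2–H, C3–H and the phenolic O–H bonds (15 to 14).** These are traced back to the C2=C3 double bond and the six benzyl ethers of 14. A single heterogeneous hydrogenation should do both. Syn addition makes rings C and D cis by necessity, and the C1 carbinol (small hydroxyl on one face, aroyl on the other) decides which face is used. The quaternary C1 thus relays its configuration to C2 and C3 before it is itself converted.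

**Ketone carbon–ring E (14 to 11 and 13, then 11 to 10).** The bond between the ketone carbon and ring E is cut to give amide 11 and Grignard reagent 13, which comes from bromide 12; 11 goes back to methyl ester 10. The ketone is introduced only after ring B is closed, because the ring closure needs a keto ester, and an ester is the acyl group that survives it. The forward steps must add one aryl group and no more, without exposing the α-ketol to base.

**C3–ring D and C1–C2 (10 to 7 and 9).** This is the central disconnection. Both bonds are cut at once, which opens ring B and leads to alkyne keto ester 7 and boronic acid 9. No other pair of cuts brings in ring D, closes the ring and creates a non-enolizable stereocentre in one step from two simple aryl building blocks. The forward reaction has to add the aryl group of 9 to C3, bring the metal on C2 to the side of ring A (a formal anti addition), and add C2 to one face of the ketone. The ring closure cannot correct an insertion that puts the metal on C3, so the regiochemistry must come from the insertion itself; this is where the risk of the route sits.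

**C3a–alkyne (7 to 5 and 6).** The C3a–C(sp) bond is cut to give aryl iodide 5 and terminal alkyne 6. Cross-coupling at this bond is reliable even next to two ortho substituents, and it brings ring C in with its final attachment to C2 already fixed.

**C–I and aryl–acyl bonds (5 to 4, then 4 to 1 and 2).** Iodide 5 goes back to glyoxylate 4 by removing the iodine; the two positions ortho to the keto ester in 4 are equivalent and activated by both ether oxygens. The aryl–acyl bond of 4 is cut to aryllithium 3, made from bromide 1, and oxalate 2.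

**C–B (9 to 1).** Boronic acid 9 is traced back to the same bromide 1, this time through arylmagnesium bromide 8, so rings A and D come from one starting material.

## Alternatives that were turned down

Alternative 1: donor/donor rhodium carbene C–H insertion (C2–C3 bond).
- Disconnection and key step: Rh2(R-PTAD)4 would decompose diazo compound A1, in which ring A carries the diazo(3,5-dimethoxyphenyl)methyl group on C3a and a 1,3-bis(4-methoxyphenyl)prop-1-en-2-yl group on C7a. The carbene at C3 would insert into the allylic, benzylic C2–H bond and give the cis-2,3-diaryl benzylidene indane A2.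
- For: C2 and C3 are set together under catalyst control, and the ring closure has no regiochemical ambiguity. On that point it is stronger than the chosen key step.
- Against: the methoxy group on C4 sits ortho to the carbene carbon and offers a competing insertion into its own C–H bonds, leading to a dihydrobenzofuran. C1 is left as an exocyclic alkene that must still be turned into the ketone with a new cis C1–H. The ether groups must be cleaved at the very end with a boron trihalide, conditions under which an all-cis C1 next to an aryl ketone is likely to equilibrate.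
- Comparison: the chosen strategy accepts a less certain ring closure but keeps benzyl ethers, removed under neutral conditions, and creates the labile C1–H in the last step.

Alternative 2: rhodium asymmetric hydroacylation, then relay from C3 (C1–C2 bond).
- Disconnection and key step: [Rh(cod)Cl]2, (R)-BINAP and AgBF4 would add the aldehyde C–H bond of the 2-(1-arylvinyl)benzaldehyde A3 across its 1,1-diarylethene and give the 3-arylindan-1-one A4 with C3 set.
- For: the ring closure is intramolecular and regiochemically fixed, and this substrate class is well established for the reaction. It is the most secure key step of the four.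
- Against: it builds one bond and one stereocentre. Ring C, ring E, the acyl carbon and two stereocentres remain to be added. α-Arylation of A4 would give the trans 2,3-relationship, so the all-cis triad would need a C1=C2 indene and hydrogenation anti to ring D; in such indenes the doubly benzylic, allylic C3–H can migrate and erase the only stereocentre.
- Comparison: it is longer and its relay runs through an enolizable, isomerizable series. The chosen strategy forms two skeletal bonds in the key step and relays through a quaternary carbinol.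

Alternative 3: rhodium (3+2) indenol annulation with hydroxyl relay (C7a–C1 and C2–C3 bonds).
- Disconnection and key step: [RhCl(C2H4)2]2 with a chiral diene would add the aryl group of boronic acid A5 across the alkyne of propargylic silyl ether A6 (C7a–C1 bond); the alkenylrhodium on C2 would then attack the diaryl ketone and give the tertiary indenol A7 with the carbinol at C3.
- For: it is as convergent as the chosen route. Its alkyne has one aryl and one alkyl terminus, so the regiochemistry of insertion is better secured than with the diarylalkyne 7; on that point it is stronger.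
- Against: the relay carbinol sits at C3, a diarylmethyl centre with no carbonyl beside it. Its removal has to pass through a planar cation or radical, which would favour the trans arrangement, and there is no counterpart to the reductive α-ketol cleavage. The 2,6-disubstituted benzophenone is a poor acceptor for the alkenylrhodium. An extra silyloxy stereocentre is carried only to be oxidized, which adds protecting-group and redox steps.
- Comparison: the chosen strategy places the carbinol at C1, next to the future ketone, where it can be replaced by hydrogen in one mild step with kinetic protonation.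

Key step: step 5

Assumption: the nickel–phosphinooxazoline catalyst is used as the enantiomer that delivers the drawn carbinol from the glyoxylate acceptor.

## Route

Step 1
Reactants: 1 1-bromo-3,5-bis(benzyloxy)benzene; 2 dimethyl oxalate
Product: 4 methyl 2-[3,5-bis(benzyloxy)phenyl]-2-oxoacetate, via aryllithium 3 (not isolated)
Conditions: n-BuLi, THF, −78 °C; then added to 2 (3 equiv), THF, −78 °C; aq NH4Cl
Reagents that add atoms: none
Why: Bromine–lithium exchange is fast at −78 °C and tolerates the benzyl ethers; inverse addition of 3 to an excess of 2 gives a tetrahedral adduct that survives until the quench, so a single acyl substitution delivers the aryl glyoxylate (α-keto ester synthesis from an aryllithium and a dialkyl oxalate).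

Step 2
Reactants: 4 methyl 2-[3,5-bis(benzyloxy)phenyl]-2-oxoacetate
Product: 5 methyl 2-[3,5-bis(benzyloxy)-2-iodophenyl]-2-oxoacetate
Conditions: NIS (1.05 equiv), CF3CO2H (0.3 equiv), MeCN, 0 °C to rt, dark
Reagents that add atoms: N-iodosuccinimide, O=C1CCC(=O)N1I
Why: Electrophilic aromatic iodination; the two equivalent positions ortho to the keto ester are each para to one benzyloxy group and ortho to the other and are less crowded than the position between the two ethers, the pattern known for 3,5-dialkoxybenzoyl compounds; one equivalent of reagent limits di-iodination and the unactivated benzyl rings should not react.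

Step 3
Reactants: 5 methyl 2-[3,5-bis(benzyloxy)-2-iodophenyl]-2-oxoacetate; 6 1-(benzyloxy)-4-ethynylbenzene
Product: 7 methyl 2-[3,5-bis(benzyloxy)-2-{[4-(benzyloxy)phenyl]ethynyl}phenyl]-2-oxoacetate
Conditions: PdCl2(PPh3)2 (5 mol %), CuI (10 mol %), Et3N, THF, 40 °C
Reagents that add atoms: none
Why: Sonogashira coupling; oxidative addition of zerovalent palladium into the C–I bond is helped by the ortho acyl group, and a tertiary amine in an alcohol-free medium should leave the electrophilic keto ester and the new ortho-alkynyl ketone untouched.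

Step 4
Reactants: 1 1-bromo-3,5-bis(benzyloxy)benzene
Product: 9 [3,5-bis(benzyloxy)phenyl]boronic acid, via arylmagnesium bromide 8 (not isolated)
Conditions: Mg (I2 cat.), THF, 50 °C; then B(OMe)3 (2 equiv), THF, −78 °C to rt; 1 M HCl
Reagents that add atoms: trimethyl borate, COB(OC)OC; water, O
Why: Magnesium insertion into the aryl bromide gives 8 with the benzyl ethers untouched; at −78 °C it adds once to an excess of trimethyl borate, and aqueous acid cleaves the remaining B–OMe bonds to give the boronic acid (borylation of a Grignard reagent).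

Step 5
Reactants: 7 methyl 2-[3,5-bis(benzyloxy)-2-{[4-(benzyloxy)phenyl]ethynyl}phenyl]-2-oxoacetate; 9 [3,5-bis(benzyloxy)phenyl]boronic acid
Product: 10 methyl (1R)-4,6-bis(benzyloxy)-3-[3,5-bis(benzyloxy)phenyl]-2-[4-(benzyloxy)phenyl]-1-hydroxy-1H-indene-1-carboxylate
Conditions: Ni(OAc)2·4H2O (10 mol %), 2-[2-(diphenylphosphanyl)phenyl]-4-phenyl-4,5-dihydrooxazole (12 mol %, antipode chosen for the (1R) product), 9 (2 equiv), CF3CH2OH, 80 °C
Reagents that add atoms: none
Why: Transmetallation of 9 to the divalent nickel acetate–phosphinooxazoline complex gives an arylnickel species that adds syn across the alkyne of 7, ring D to C3 and nickel to C2. The alkenylnickel, conjugated with ring C, inverts its geometry reversibly until nickel is cis to ring A, and this isomer adds to the keto carbonyl on C7a (C1–C2 bond); protonolysis of the nickel alkoxide by the solvent releases 10 and divalent nickel. The closest known reaction type is the nickel-catalysed enantioselective anti-carbometallative arylative cyclization of alkyne-tethered ketones with arylboronic acids. Ring B closes by a 5-exo-trig attack of C2 on the carbonyl carbon, with the C2=C3 bond ending up inside the ring. C1 is the only new stereocentre, and its configuration is set by the chiral ligand, which differentiates the two faces of the ketone in the carbonyl insertion. The step needs two selectivities: alkyne insertion must outrun direct 1,2-arylation of the activated ketone, which the strong binding of the alkyne to the arylnickel species should provide, and the insertion must put nickel on C2. The latter is not enforced by ring size and rests on the substrate: the ortho and para benzyloxy groups of ring A make C3 the alkyne carbon that accepts the migrating aryl group, and nickel on C2 is flanked by the unhindered, conjugating ring C instead of the doubly ortho-substituted ring A. The ester carbonyl is less electrophilic than the ketone and is not expected to compete.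

Step 6
Reactants: 10 methyl (1R)-4,6-bis(benzyloxy)-3-[3,5-bis(benzyloxy)phenyl]-2-[4-(benzyloxy)phenyl]-1-hydroxy-1H-indene-1-carboxylate
Product: 11 (1R)-4,6-bis(benzyloxy)-3-[3,5-bis(benzyloxy)phenyl]-2-[4-(benzyloxy)phenyl]-1-hydroxy-N-methoxy-N-methyl-1H-indene-1-carboxamide
Conditions: MeNHOMe·HCl (5 equiv), iPrMgCl (10 equiv), THF, −20 to 0 °C
Reagents that add atoms: N,O-dimethylhydroxylamine hydrochloride, CNOC.Cl
Why: Aminolysis of the methyl ester by the chloromagnesium amide formed in the flask (Weinreb amide synthesis); the tertiary hydroxyl is carried as its magnesium alkoxide, and C1, being quaternary, cannot epimerize.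

Step 7
Reactants: 11 (1R)-4,6-bis(benzyloxy)-3-[3,5-bis(benzyloxy)phenyl]-2-[4-(benzyloxy)phenyl]-1-hydroxy-N-methoxy-N-methyl-1H-indene-1-carboxamide; 12 1-(benzyloxy)-4-bromobenzene
Product: 14 [(1R)-4,6-bis(benzyloxy)-3-[3,5-bis(benzyloxy)phenyl]-2-[4-(benzyloxy)phenyl]-1-hydroxy-1H-inden-1-yl][4-(benzyloxy)phenyl]methanone, via Grignard reagent 13 (not isolated)
Conditions: 12, Mg, THF, 40 °C; then 11, THF, 0 °C to rt (4 equiv of 13); aq NH4Cl, 0 °C
Reagents that add atoms: none
Why: Weinreb ketone synthesis: one equivalent of 13 deprotonates the hydroxyl, and a further one adds to the amide to give a chelated tetrahedral intermediate that resists a second addition and releases the ketone only on the cold, mildly acidic quench, so the α-ketol is not exposed to base and α-ketol rearrangement should be avoided.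

Step 8
Reactants: 14 [(1R)-4,6-bis(benzyloxy)-3-[3,5-bis(benzyloxy)phenyl]-2-[4-(benzyloxy)phenyl]-1-hydroxy-1H-inden-1-yl][4-(benzyloxy)phenyl]methanone
Product: 15 [(1S,2S,3R)-3-(3,5-dihydroxyphenyl)-1,4,6-trihydroxy-2-(4-hydroxyphenyl)-2,3-dihydro-1H-inden-1-yl](4-hydroxyphenyl)methanone
Conditions: H2 (4 bar), 10% Pd/C, EtOAc/MeOH, rt
Reagents that add atoms: none
Why: Heterogeneous hydrogenation: the six aryl benzyl ethers are cleaved by hydrogenolysis, and hydrogen adds syn to the C2=C3 bond from the face that carries the small C1 hydroxyl and not the aroyl group, which places both new hydrogens cis to the hydroxyl and rings C and D cis to the aroyl group (C2 and C3 set by the C1 stereocentre); the C1 hydroxyl, tertiary and α to a carbonyl, should resist hydrogenolysis in neutral medium.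

Step 9
Reactants: 15 [(1S,2S,3R)-3-(3,5-dihydroxyphenyl)-1,4,6-trihydroxy-2-(4-hydroxyphenyl)-2,3-dihydro-1H-inden-1-yl](4-hydroxyphenyl)methanone
Product: 17 [(1R,2R,3R)-3-(3,5-dihydroxyphenyl)-4,6-dihydroxy-2-(4-hydroxyphenyl)-2,3-dihydro-1H-inden-1-yl](4-hydroxyphenyl)methanone, via samarium enolate 16 (not isolated)
Conditions: SmI2 (2.5 equiv, 0.1 M in THF), THF/MeOH (10:1), −78 °C; AcOH, −78 °C; pH 5 aqueous work-up
Reagents that add atoms: none
Why: Reductive cleavage of an α-hydroxy ketone by SmI2: electron transfer to the aryl ketone gives a ketyl that expels the C1 oxygen, a second electron gives enolate 16, and at −78 °C the planar C1 is protonated from the face opposite the neighbouring C2 aryl group, the face the hydroxyl left, so that the aroyl group stays cis to rings C and D (kinetic protonation); the cold acidic quench avoids equilibration of the labile C1.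

## Compound list

1 | 1-bromo-3,5-bis(benzyloxy)benzene | Brc1cc(OCc2ccccc2)cc(OCc2ccccc2)c1 | starting material
2 | dimethyl oxalate | COC(=O)C(=O)OC | starting material
3 | [3,5-bis(benzyloxy)phenyl]lithium | [Li]c1cc(OCc2ccccc2)cc(OCc2ccccc2)c1 | intermediate
4 | methyl 2-[3,5-bis(benzyloxy)phenyl]-2-oxoacetate | COC(=O)C(=O)c1cc(OCc2ccccc2)cc(OCc2ccccc2)c1 | intermediate
5 | methyl 2-[3,5-bis(benzyloxy)-2-iodophenyl]-2-oxoacetate | COC(=O)C(=O)c1cc(OCc2ccccc2)cc(OCc2ccccc2)c1I | intermediate
6 | 1-(benzyloxy)-4-ethynylbenzene | C#Cc1ccc(OCc2ccccc2)cc1 | starting material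
7 | methyl 2-[3,5-bis(benzyloxy)-2-{[4-(benzyloxy)phenyl]ethynyl}phenyl]-2-oxoacetate | COC(=O)C(=O)c1cc(OCc2ccccc2)cc(OCc2ccccc2)c1C#Cc1ccc(OCc2ccccc2)cc1 | intermediate
8 | [3,5-bis(benzyloxy)phenyl]magnesium bromide | Br[Mg]c1cc(OCc2ccccc2)cc(OCc2ccccc2)c1 | intermediate
9 | [3,5-bis(benzyloxy)phenyl]boronic acid | OB(O)c1cc(OCc2ccccc2)cc(OCc2ccccc2)c1 | intermediate
10 | methyl (1R)-4,6-bis(benzyloxy)-3-[3,5-bis(benzyloxy)phenyl]-2-[4-(benzyloxy)phenyl]-1-hydroxy-1H-indene-1-carboxylate | COC(=O)[C@@]1(O)c2cc(OCc3ccccc3)cc(OCc3ccccc3)c2C(c2cc(OCc3ccccc3)cc(OCc3ccccc3)c2)=C1c1ccc(OCc2ccccc2)cc1 | intermediate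
11 | (1R)-4,6-bis(benzyloxy)-3-[3,5-bis(benzyloxy)phenyl]-2-[4-(benzyloxy)phenyl]-1-hydroxy-N-methoxy-N-methyl-1H-indene-1-carboxamide | CON(C)C(=O)[C@@]1(O)c2cc(OCc3ccccc3)cc(OCc3ccccc3)c2C(c2cc(OCc3ccccc3)cc(OCc3ccccc3)c2)=C1c1ccc(OCc2ccccc2)cc1 | intermediate
12 | 1-(benzyloxy)-4-bromobenzene | Brc1ccc(OCc2ccccc2)cc1 | starting material
13 | [4-(benzyloxy)phenyl]magnesium bromide | Br[Mg]c1ccc(OCc2ccccc2)cc1 | intermediate
14 | [(1R)-4,6-bis(benzyloxy)-3-[3,5-bis(benzyloxy)phenyl]-2-[4-(benzyloxy)phenyl]-1-hydroxy-1H-inden-1-yl][4-(benzyloxy)phenyl]methanone | O=C(c1ccc(OCc2ccccc2)cc1)[C@@]1(O)c2cc(OCc3ccccc3)cc(OCc3ccccc3)c2C(c2cc(OCc3ccccc3)cc(OCc3ccccc3)c2)=C1c1ccc(OCc2ccccc2)cc1 | intermediate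
15 | [(1S,2S,3R)-3-(3,5-dihydroxyphenyl)-1,4,6-trihydroxy-2-(4-hydroxyphenyl)-2,3-dihydro-1H-inden-1-yl](4-hydroxyphenyl)methanone | O=C(c1ccc(O)cc1)[C@@]1(O)c2cc(O)cc(O)c2[C@@H](c2cc(O)cc(O)c2)[C@H]1c1ccc(O)cc1 | intermediate
16 | diiodo{[(2S,3R)-3-(3,5-dihydroxyphenyl)-4,6-dihydroxy-2-(4-hydroxyphenyl)-2,3-dihydro-1H-inden-1-ylidene](4-hydroxyphenyl)methoxy}samarium (samarium enolate) | I[Sm](I)OC(c1ccc(O)cc1)=C1c2cc(O)cc(O)c2[C@@H](c2cc(O)cc(O)c2)[C@H]1c1ccc(O)cc1 | intermediate
17 | [(1R,2R,3R)-3-(3,5-dihydroxyphenyl)-4,6-dihydroxy-2-(4-hydroxyphenyl)-2,3-dihydro-1H-inden-1-yl](4-hydroxyphenyl)methanone | O=C(c1ccc(O)cc1)[C@H]1c2cc(O)cc(O)c2[C@@H](c2cc(O)cc(O)c2)[C@H]1c1ccc(O)cc1 | target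

## Step count and least certain steps

Total step count: 9. Longest linear sequence: 8 steps (1 to 4 to 5 to 7 to 10 to 11 to 14 to 15 to 17); step 4 is a one-step branch.

**Step 5 (key step).** The most likely failure is insertion of the alkyne the other way round, with ring D going to C2 and nickel to C3. C3 is crowded by the doubly ortho-substituted ring A, and ring C is itself a donor, so the electronic bias towards C3 is small. An alkenylnickel on C3 cannot close ring B and would be consumed by protonation or by attack on the ester. Direct transfer of the aryl group to the very electrophilic keto carbonyl, and low asymmetric induction with a glyoxylate acceptor, are further possibilities. A first adjustment within the strategy would be an acyl instead of a benzyl group on the ring C oxygen, to make C3 the more electrophilic alkyne carbon.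

The fallback sets out from 4, draws on 1 and 12 as well, and returns at 10; it closes ring B by forming the C3–C3a bond instead. Aryllithium 3, generated from 1 as in step 1, is acylated with N-methoxy-N-methylacetamide to give 1-[3,5-bis(benzyloxy)phenyl]ethan-1-one F1. Palladium-catalysed α-arylation with 12 (Pd2(dba)3, Xantphos, NaOtBu, toluene, 80 °C) gives 1-[3,5-bis(benzyloxy)phenyl]-2-[4-(benzyloxy)phenyl]ethan-1-one F2. Deprotonation with LDA (THF, −78 °C) and aldol addition to the keto carbonyl of 4 give methyl 2,4-bis[3,5-bis(benzyloxy)phenyl]-3-[4-(benzyloxy)phenyl]-2-hydroxy-4-oxobutanoate F3 as a mixture of diastereomers. Acid (p-TsOH, toluene, 60 °C) should then bring about cyclodehydration: the ring carbon ortho to the carbinol, activated by its ortho and para benzyloxy groups, attacks the aryl ketone, and loss of water gives racemic methyl 4,6-bis(benzyloxy)-3-[3,5-bis(benzyloxy)phenyl]-2-[4-(benzyloxy)phenyl]-1-hydroxy-1H-indene-1-carboxylate F4. Preparative chromatography on a chiral stationary phase delivers 10.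

**Step 8.** The crowded tetrasubstituted C2=C3 bond may resist saturation under conditions mild enough to spare the rest of the molecule. Forcing conditions invite hydrogenolysis of the benzylic C1–O bond and reduction of the aryl ketone. Addition from the aroyl face would give the wrong configuration at C2 and C3.

The fallback sets out from 14 and returns at 15; it separates the two tasks. Homogeneous hydrogenation with [Ir(cod)(PCy3)(py)]PF6 (H2, CH2Cl2), which binds the C1 hydroxyl and delivers hydrogen from its face while leaving benzyl ethers intact, gives the hexabenzyl ether of 15 F5. A short hydrogenolysis over Pd(OH)2/C (H2, EtOAc/MeOH) then removes the benzyl groups to give 15.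

**Step 9.** Protonation of the enolate may occur from the wrong face, or the new C1 centre may equilibrate during the reaction or the isolation of the polyphenol. Over-reduction of the ketone by excess reductant is also possible.

The fallback sets out from 15 and returns at 17; it sets C1 in a separate, non-reductive step on a protected compound. The six phenols of 15 are silylated (TBSCl, imidazole, DMF; the tertiary hydroxyl stays free) to give the hexakis(tert-butyldimethylsilyl) ether of 15 F6. SmI2 in THF/MeOH removes the C1 hydroxyl and gives, whatever the configuration at C1, the hexakis(tert-butyldimethylsilyl) ether of the deoxygenated ketone as its C1 epimers F7. Deprotonation with LDA (THF, −78 °C) and protonation at −78 °C with a hindered phenol from the face opposite ring C give the hexakis(tert-butyldimethylsilyl) ether of 17 F8. HF·pyridine in THF, buffered with pyridine, removes the silyl groups to give 17.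

**Step 7.** Addition of 13 to the crowded amide carbon next to a magnesium alkoxide may be sluggish. If the tetrahedral intermediate collapses before the quench, the α-ketol is exposed to base and may undergo ring expansion by α-ketol rearrangement.

The fallback sets out from 10 and returns at 14; it builds the ketone by addition to an aldehyde. Reduction of the ester with LiAlH4 (THF, 0 °C) gives (1R)-4,6-bis(benzyloxy)-3-[3,5-bis(benzyloxy)phenyl]-2-[4-(benzyloxy)phenyl]-1-(hydroxymethyl)-1H-inden-1-ol F9. Oxidation of the primary alcohol (SO3·pyridine, DMSO, Et3N) gives the hydroxy aldehyde (1R)-4,6-bis(benzyloxy)-3-[3,5-bis(benzyloxy)phenyl]-2-[4-(benzyloxy)phenyl]-1-hydroxy-1H-indene-1-carbaldehyde F10. Addition of 13 gives (1R)-4,6-bis(benzyloxy)-3-[3,5-bis(benzyloxy)phenyl]-2-[4-(benzyloxy)phenyl]-1-{[4-(benzyloxy)phenyl](hydroxy)methyl}-1H-inden-1-ol F11 as a mixture of carbinol epimers. Oxidation of the secondary benzylic alcohol with IBX in DMSO, which converts vicinal diols into α-ketols without cleaving the C–C bond, gives 14.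

## Further compounds

F1 | step 5 | 1-[3,5-bis(benzyloxy)phenyl]ethan-1-one | CC(=O)c1cc(OCc2ccccc2)cc(OCc2ccccc2)c1
F2 | step 5 | 1-[3,5-bis(benzyloxy)phenyl]-2-[4-(benzyloxy)phenyl]ethan-1-one | O=C(Cc1ccc(OCc2ccccc2)cc1)c1cc(OCc2ccccc2)cc(OCc2ccccc2)c1
F3 | step 5 | methyl 2,4-bis[3,5-bis(benzyloxy)phenyl]-3-[4-(benzyloxy)phenyl]-2-hydroxy-4-oxobutanoate (diastereomer mixture) | COC(=O)C(O)(c1cc(OCc2ccccc2)cc(OCc2ccccc2)c1)C(c1ccc(OCc2ccccc2)cc1)C(=O)c1cc(OCc2ccccc2)cc(OCc2ccccc2)c1
F4 | step 5 | racemic methyl 4,6-bis(benzyloxy)-3-[3,5-bis(benzyloxy)phenyl]-2-[4-(benzyloxy)phenyl]-1-hydroxy-1H-indene-1-carboxylate | COC(=O)C1(O)c2cc(OCc3ccccc3)cc(OCc3ccccc3)c2C(c2cc(OCc3ccccc3)cc(OCc3ccccc3)c2)=C1c1ccc(OCc2ccccc2)cc1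
F5 | step 8 | [(1S,2S,3R)-4,6-bis(benzyloxy)-3-[3,5-bis(benzyloxy)phenyl]-2-[4-(benzyloxy)phenyl]-1-hydroxy-2,3-dihydro-1H-inden-1-yl][4-(benzyloxy)phenyl]methanone | O=C(c1ccc(OCc2ccccc2)cc1)[C@@]1(O)c2cc(OCc3ccccc3)cc(OCc3ccccc3)c2[C@@H](c2cc(OCc3ccccc3)cc(OCc3ccccc3)c2)[C@H]1c1ccc(OCc2ccccc2)cc1
F6 | step 9 | [(1S,2S,3R)-4,6-bis[(tert-butyldimethylsilyl)oxy]-3-{3,5-bis[(tert-butyldimethylsilyl)oxy]phenyl}-2-{4-[(tert-butyldimethylsilyl)oxy]phenyl}-1-hydroxy-2,3-dihydro-1H-inden-1-yl]{4-[(tert-butyldimethylsilyl)oxy]phenyl}methanone | O=C(c1ccc(O[Si](C)(C)C(C)(C)C)cc1)[C@@]1(O)c2cc(O[Si](C)(C)C(C)(C)C)cc(O[Si](C)(C)C(C)(C)C)c2[C@@H](c2cc(O[Si](C)(C)C(C)(C)C)cc(O[Si](C)(C)C(C)(C)C)c2)[C@H]1c1ccc(O[Si](C)(C)C(C)(C)C)cc1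
F7 | step 9 | [(2R,3R)-4,6-bis[(tert-butyldimethylsilyl)oxy]-3-{3,5-bis[(tert-butyldimethylsilyl)oxy]phenyl}-2-{4-[(tert-butyldimethylsilyl)oxy]phenyl}-2,3-dihydro-1H-inden-1-yl]{4-[(tert-butyldimethylsilyl)oxy]phenyl}methanone (mixture of C1 epimers) | O=C(c1ccc(O[Si](C)(C)C(C)(C)C)cc1)C1c2cc(O[Si](C)(C)C(C)(C)C)cc(O[Si](C)(C)C(C)(C)C)c2[C@@H](c2cc(O[Si](C)(C)C(C)(C)C)cc(O[Si](C)(C)C(C)(C)C)c2)[C@H]1c1ccc(O[Si](C)(C)C(C)(C)C)cc1
F8 | step 9 | [(1R,2R,3R)-4,6-bis[(tert-butyldimethylsilyl)oxy]-3-{3,5-bis[(tert-butyldimethylsilyl)oxy]phenyl}-2-{4-[(tert-butyldimethylsilyl)oxy]phenyl}-2,3-dihydro-1H-inden-1-yl]{4-[(tert-butyldimethylsilyl)oxy]phenyl}methanone | O=C(c1ccc(O[Si](C)(C)C(C)(C)C)cc1)[C@H]1c2cc(O[Si](C)(C)C(C)(C)C)cc(O[Si](C)(C)C(C)(C)C)c2[C@@H](c2cc(O[Si](C)(C)C(C)(C)C)cc(O[Si](C)(C)C(C)(C)C)c2)[C@H]1c1ccc(O[Si](C)(C)C(C)(C)C)cc1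
F9 | step 7 | (1R)-4,6-bis(benzyloxy)-3-[3,5-bis(benzyloxy)phenyl]-2-[4-(benzyloxy)phenyl]-1-(hydroxymethyl)-1H-inden-1-ol | OC[C@@]1(O)c2cc(OCc3ccccc3)cc(OCc3ccccc3)c2C(c2cc(OCc3ccccc3)cc(OCc3ccccc3)c2)=C1c1ccc(OCc2ccccc2)cc1
F10 | step 7 | (1R)-4,6-bis(benzyloxy)-3-[3,5-bis(benzyloxy)phenyl]-2-[4-(benzyloxy)phenyl]-1-hydroxy-1H-indene-1-carbaldehyde | O=C[C@@]1(O)c2cc(OCc3ccccc3)cc(OCc3ccccc3)c2C(c2cc(OCc3ccccc3)cc(OCc3ccccc3)c2)=C1c1ccc(OCc2ccccc2)cc1
F11 | step 7 | (1R)-4,6-bis(benzyloxy)-3-[3,5-bis(benzyloxy)phenyl]-2-[4-(benzyloxy)phenyl]-1-{[4-(benzyloxy)phenyl](hydroxy)methyl}-1H-inden-1-ol (carbinol epimers) | OC(c1ccc(OCc2ccccc2)cc1)[C@@]1(O)c2cc(OCc3ccccc3)cc(OCc3ccccc3)c2C(c2cc(OCc3ccccc3)cc(OCc3ccccc3)c2)=C1c1ccc(OCc2ccccc2)cc1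
A1 | alternative 1 | 1-[diazo(3,5-dimethoxyphenyl)methyl]-2-[1,3-bis(4-methoxyphenyl)prop-1-en-2-yl]-4,6-dimethoxybenzene | COc1ccc(cc1)/C=C(/Cc1ccc(OC)cc1)\c1cc(OC)cc(OC)c1C(=[N+]=[N-])c1cc(OC)cc(OC)c1
A2 | alternative 1 | cis-4,6-dimethoxy-3-(3,5-dimethoxyphenyl)-1-(4-methoxybenzylidene)-2-(4-methoxyphenyl)indane, C2 and C3 as in the target | COc1ccc(cc1)/C=C1\c2cc(OC)cc(OC)c2[C@@H](c2cc(OC)cc(OC)c2)[C@H]1c1ccc(OC)cc1
A3 | alternative 2 | 3,5-bis(benzyloxy)-2-{1-[3,5-bis(benzyloxy)phenyl]ethenyl}benzaldehyde | O=Cc1cc(OCc2ccccc2)cc(OCc2ccccc2)c1C(=C)c1cc(OCc2ccccc2)cc(OCc2ccccc2)c1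
A4 | alternative 2 | (3R)-4,6-bis(benzyloxy)-3-[3,5-bis(benzyloxy)phenyl]-2,3-dihydro-1H-inden-1-one | O=C1c2cc(OCc3ccccc3)cc(OCc3ccccc3)c2[C@@H](c2cc(OCc3ccccc3)cc(OCc3ccccc3)c2)C1
A5 | alternative 3 | {3,5-bis(benzyloxy)-2-[3,5-bis(benzyloxy)benzoyl]phenyl}boronic acid | OB(O)c1cc(OCc2ccccc2)cc(OCc2ccccc2)c1C(=O)c1cc(OCc2ccccc2)cc(OCc2ccccc2)c1
A6 | alternative 3 | ({1,3-bis[4-(benzyloxy)phenyl]prop-2-yn-1-yl}oxy)(tert-butyl)dimethylsilane, carbinol configured as in A7 | CC(C)(C)[Si](C)(C)O[C@H](c1ccc(OCc2ccccc2)cc1)C#Cc1ccc(OCc2ccccc2)cc1
A7 | alternative 3 | 5,7-bis(benzyloxy)-1-[3,5-bis(benzyloxy)phenyl]-2-[4-(benzyloxy)phenyl]-3-{[4-(benzyloxy)phenyl][(tert-butyldimethylsilyl)oxy]methyl}-1H-inden-1-ol, configured as in the SMILES | CC(C)(C)[Si](C)(C)O[C@H](c1ccc(OCc2ccccc2)cc1)C=1c2cc(OCc3ccccc3)cc(OCc3ccccc3)c2[C@@](O)(c2cc(OCc3ccccc3)cc(OCc3ccccc3)c2)C=1c1ccc(OCc2ccccc2)cc1
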